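The pyranone ring is disconnected at C2–C3 and C4–C4a, which leads back to an acyclic diazomethyl ketone of an α-aryloxy acid in which C4 is still bonded to C2. In one flask, photochemical Wolff rearrangement shifts the quaternary C2 from the carbonyl carbon to the diazo carbon with retention (C2–C3), and the resulting ketene, turned into an acyl triflate by catalytic TfOH, acylates C4a (C4–C4a). The step exploits the 1,3-relationship of C2 and C4 in the pyranone ring and the activation of C4a by the ortho ether oxygen O1. The C2 stereocentre comes from (R)-lactic acid by self-regeneration of stereocentres and one Mitsunobu inversion.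

Key step: step 11

Remark: locants such as O1, C2, C4a refer to the chroman-4-one numbering of the target, and compounds 1, 5, 6 and 8 are taken as purchased.

Step 1
Reactants: 1 3-bromo-4-hydroxybenzaldehyde
Product: 2 3-bromo-4-(triisopropylsilyloxy)benzaldehyde
Conditions: TIPSCl, imidazole, DMF, rt
Reagents that add atoms: chlorotriisopropylsilane, CC(C)[Si](Cl)(C(C)C)C(C)C
Why: Silyl ether formation on the acidic bromophenol masks the oxygen that becomes the C6 hydroxyl with a bulky group that should last until fluoride is used.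

Step 2
Reactants: 2 3-bromo-4-(triisopropylsilyloxy)benzaldehyde
Product: 4 3-bromo-4-(triisopropylsilyloxy)phenol, via aryl formate 3 (not isolated)
Conditions: mCPBA, CH2Cl2, 0 °C → rt; then Et3N (cat.), MeOH, 0 °C
Reagents that add atoms: 3-chloroperoxybenzoic acid (mCPBA), OOC(=O)c1cccc(Cl)c1
Why: Baeyer–Villiger (Dakin-type) oxidation, in which the electron-rich para-silyloxyaryl group migrates to oxygen, gives formate 3, and its mild methanolysis should free only the new phenol.

Step 3
Reactants: 5 (R)-lactic acid; 6 pivalaldehyde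
Product: 7 (2R,5R)-2-tert-butyl-5-methyl-1,3-dioxolan-4-one
Conditions: TsOH·H2O (cat.), H2SO4 (cat.), pentane, reflux, Dean–Stark trap; recrystallisation from pentane/Et2O at −78 °C
Reagents that add atoms: none
Why: Acid-catalysed acetalisation sets the new acetal centre with tert-butyl cis to methyl (thermodynamic preference, upgraded by crystallisation), which stores the lactic acid configuration for self-regeneration of stereocentres.

Step 4
Reactants: 7 (2R,5R)-2-tert-butyl-5-methyl-1,3-dioxolan-4-one; 8 5-bromo-2-methylpent-2-ene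
Product: 10 (2R,5S)-2-tert-butyl-5-methyl-5-(4-methylpent-3-en-1-yl)-1,3-dioxolan-4-one, via lithium enolate 9 (not isolated)
Conditions: LiN(iPr)2 (LDA), THF, −78 °C; then 8, DMPU, −78 → −20 °C
Reagents that add atoms: none
Why: Enolate alkylation (SN2) on the face opposite the tert-butyl group puts the new chain where the hydrogen was and so sets the quaternary centre as 5S.

Step 5
Reactants: 10 (2R,5S)-2-tert-butyl-5-methyl-5-(4-methylpent-3-en-1-yl)-1,3-dioxolan-4-one
Product: 11 (2R,5S)-2-tert-butyl-5-(4-hydroxy-4-methylpentyl)-5-methyl-1,3-dioxolan-4-one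
Conditions: Co(acac)2 (cat.), PhSiH3, O2 (1 atm), THF, rt
Reagents that add atoms: dioxygen, O=O
Why: Mukaiyama hydration (metal hydride hydrogen-atom transfer, then trapping of the tertiary radical by O2) should add water in the Markovnikov sense without acid or base that would open the dioxolanone.

Step 6
Reactants: 11 (2R,5S)-2-tert-butyl-5-(4-hydroxy-4-methylpentyl)-5-methyl-1,3-dioxolan-4-one
Product: 12 (2R,5S)-2-tert-butyl-5-methyl-5-[4-methyl-4-(triethylsilyloxy)pentyl]-1,3-dioxolan-4-one
Conditions: TESOTf, 2,6-lutidine, CH2Cl2, −78 → 0 °C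
Reagents that add atoms: triethylsilyl trifluoromethanesulfonate, CC[Si](CC)(CC)OS(=O)(=O)C(F)(F)F
Why: Silylation with the reactive silyl triflate protects the tertiary alcohol against the chlorinating reagent of step 10 and the ketene of step 11.

Step 7
Reactants: 12 (2R,5S)-2-tert-butyl-5-methyl-5-[4-methyl-4-(triethylsilyloxy)pentyl]-1,3-dioxolan-4-one
Product: 13 allyl (S)-2-hydroxy-2,6-dimethyl-6-(triethylsilyloxy)heptanoate
Conditions: allyl alcohol, NaH (cat.), THF, 0 °C → rt
Reagents that add atoms: prop-2-en-1-ol (allyl alcohol), C=CCO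
Why: Transesterification by catalytic allyloxide opens the activated lactone and the hemiacetal alkoxide expels pivalaldehyde, which leaves the stereocentre untouched and gives an ester that can later be cleaved without base.

Step 8
Reactants: 13 allyl (S)-2-hydroxy-2,6-dimethyl-6-(triethylsilyloxy)heptanoate; 4 3-bromo-4-(triisopropylsilyloxy)phenol
Product: 14 allyl (R)-2-[3-bromo-4-(triisopropylsilyloxy)phenoxy]-2,6-dimethyl-6-(triethylsilyloxy)heptanoate
Conditions: PPh3, DIAD, toluene, 0 °C → 80 °C
Reagents that add atoms: none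
Why: Mitsunobu etherification of a tertiary α-hydroxy ester is an SN2 displacement of the alkoxyphosphonium ion by the phenoxide, assisted by the adjacent ester, and its inversion turns the 2S alcohol into the 2R aryl ether.

Step 9
Reactants: 14 allyl (R)-2-[3-bromo-4-(triisopropylsilyloxy)phenoxy]-2,6-dimethyl-6-(triethylsilyloxy)heptanoate
Product: 15 (R)-2-[3-bromo-4-(triisopropylsilyloxy)phenoxy]-2,6-dimethyl-6-(triethylsilyloxy)heptanoic acid
Conditions: Pd(PPh3)4 (cat.), morpholine, THF, rt; work-up with pH 5 buffer
Reagents that add atoms: none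
Why: Tsuji–Trost deallylation, in which zerovalent palladium ionises the allyl ester and morpholine captures the π-allyl complex, should free the acid while sparing both silyl ethers and the aryl bromide.

Step 10
Reactants: 15 (R)-2-[3-bromo-4-(triisopropylsilyloxy)phenoxy]-2,6-dimethyl-6-(triethylsilyloxy)heptanoic acid
Product: 17 (R)-3-[3-bromo-4-(triisopropylsilyloxy)phenoxy]-1-diazo-3,7-dimethyl-7-(triethylsilyloxy)octan-2-one, via acid chloride 16 (not isolated)
Conditions: 1-chloro-N,N,2-trimethylprop-1-en-1-amine, CH2Cl2, 0 °C → rt; then CH2N2 (excess), Et2O, 0 °C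
Reagents that add atoms: diazomethane, C=[N+]=[N-]
Why: Neutral acid chloride formation followed by C-acylation of diazomethane (first stage of an Arndt–Eistert sequence) should give the α-diazoketone, with excess diazomethane taking up the HCl.

Step 11
Reactants: 17 (R)-3-[3-bromo-4-(triisopropylsilyloxy)phenoxy]-1-diazo-3,7-dimethyl-7-(triethylsilyloxy)octan-2-one
Product: 19 (R)-7-bromo-2-methyl-2-[4-methyl-4-(triethylsilyloxy)pentyl]-6-(triisopropylsilyloxy)chroman-4-one, via ketene 18 (not isolated)
Conditions: hν (365 nm LED), CH2Cl2 (0.01 M), −78 °C; then TfOH (10 mol %), −78 → −30 °C; Et3N quench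
Reagents that add atoms: none
Why: Proposed new method: irradiation expels N2 from 17 and, in a concerted Wolff 1,2-shift, the fully substituted carbon (the later C2) migrates from the carbonyl carbon to the diazo carbon, which forms C2–C3 and gives ketene 18; catalytic TfOH then adds to the ketene to give an acyl triflate (acylium ion pair) that attacks the ring carbon ortho to the ether oxygen, forming C4–C4a, and loss of the ring proton regenerates TfOH. The closest known reaction types are the Arndt–Eistert homologation, in which the same ketene is trapped by water, followed by acid-mediated cyclisation of the 3-aryloxypropanoic acid, and the catalyst-free acylation of arenes by acyl triflates made from ketenes and TfOH; what is new is their merger on an α-aryloxy diazoketone. The pyranone ring closes in a six-membered intramolecular Friedel–Crafts acylation (6-exo-dig attack on the sp carbon of the acylium ion). No new stereocentre is formed: C2 is carried over unchanged because the migrating carbon keeps its configuration in the Wolff shift and is never planar afterwards. The step needs chemoselectivity for migration over carbene reactions and for C-acylation over ketene dimerisation, secured by metal-free photolysis at high dilution and by adding the acid only after the diazoketone is consumed (acid on the diazoketone would alkylate the arene and give a chroman-3-one). It also needs regioselectivity between the two carbons ortho to O1, secured because the one para to bromine is unhindered whereas the other is flanked by O1 and Br, while the carbon ortho to the silyloxy group cannot be reached in a six-membered transition state.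

Step 12
Reactants: 19 (R)-7-bromo-2-methyl-2-[4-methyl-4-(triethylsilyloxy)pentyl]-6-(triisopropylsilyloxy)chroman-4-one
Product: 20 (R)-7-bromo-6-hydroxy-2-(4-hydroxy-4-methylpentyl)-2-methylchroman-4-one
Conditions: TBAF, AcOH (1:1), THF, 0 °C → rt
Reagents that add atoms: none
Why: Fluoride-mediated desilylation buffered with acetic acid should cleave both silyl ethers while avoiding basic conditions that could open the pyranone ring by retro-oxa-Michael reaction and erode C2.

Compound list
1 | 3-bromo-4-hydroxybenzaldehyde | O=Cc1ccc(O)c(Br)c1 | starting material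
2 | 3-bromo-4-(triisopropylsilyloxy)benzaldehyde | O=Cc1ccc(O[Si](C(C)C)(C(C)C)C(C)C)c(Br)c1 | intermediate
3 | 3-bromo-4-(triisopropylsilyloxy)phenyl formate (not isolated) | O=COc1ccc(O[Si](C(C)C)(C(C)C)C(C)C)c(Br)c1 | intermediate
4 | 3-bromo-4-(triisopropylsilyloxy)phenol | Oc1ccc(O[Si](C(C)C)(C(C)C)C(C)C)c(Br)c1 | intermediate
5 | (R)-lactic acid | C[C@@H](O)C(=O)O | starting material
6 | pivalaldehyde (2,2-dimethylpropanal) | CC(C)(C)C=O | starting material
7 | (2R,5R)-2-tert-butyl-5-methyl-1,3-dioxolan-4-one | C[C@H]1O[C@@H](C(C)(C)C)OC1=O | intermediate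
8 | 5-bromo-2-methylpent-2-ene | CC(C)=CCCBr | starting material
9 | lithium (2R)-2-tert-butyl-5-methyl-1,3-dioxol-4-olate, the enolate of 7 (not isolated) | CC1=C([O-])O[C@H](C(C)(C)C)O1.[Li+] | intermediate
10 | (2R,5S)-2-tert-butyl-5-methyl-5-(4-methylpent-3-en-1-yl)-1,3-dioxolan-4-one | C[C@@]1(CCC=C(C)C)O[C@@H](C(C)(C)C)OC1=O | intermediate
11 | (2R,5S)-2-tert-butyl-5-(4-hydroxy-4-methylpentyl)-5-methyl-1,3-dioxolan-4-one | C[C@@]1(CCCC(C)(C)O)O[C@@H](C(C)(C)C)OC1=O | intermediate
12 | (2R,5S)-2-tert-butyl-5-methyl-5-[4-methyl-4-(triethylsilyloxy)pentyl]-1,3-dioxolan-4-one | C[C@@]1(CCCC(C)(C)O[Si](CC)(CC)CC)O[C@@H](C(C)(C)C)OC1=O | intermediate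
13 | allyl (S)-2-hydroxy-2,6-dimethyl-6-(triethylsilyloxy)heptanoate | C=CCOC(=O)[C@@](C)(O)CCCC(C)(C)O[Si](CC)(CC)CC | intermediate
14 | allyl (R)-2-[3-bromo-4-(triisopropylsilyloxy)phenoxy]-2,6-dimethyl-6-(triethylsilyloxy)heptanoate | C=CCOC(=O)[C@](C)(Oc1ccc(O[Si](C(C)C)(C(C)C)C(C)C)c(Br)c1)CCCC(C)(C)O[Si](CC)(CC)CC | intermediate
15 | (R)-2-[3-bromo-4-(triisopropylsilyloxy)phenoxy]-2,6-dimethyl-6-(triethylsilyloxy)heptanoic acid | OC(=O)[C@](C)(Oc1ccc(O[Si](C(C)C)(C(C)C)C(C)C)c(Br)c1)CCCC(C)(C)O[Si](CC)(CC)CC | intermediate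
16 | (R)-2-[3-bromo-4-(triisopropylsilyloxy)phenoxy]-2,6-dimethyl-6-(triethylsilyloxy)heptanoyl chloride (not isolated) | ClC(=O)[C@](C)(Oc1ccc(O[Si](C(C)C)(C(C)C)C(C)C)c(Br)c1)CCCC(C)(C)O[Si](CC)(CC)CC | intermediate
17 | (R)-3-[3-bromo-4-(triisopropylsilyloxy)phenoxy]-1-diazo-3,7-dimethyl-7-(triethylsilyloxy)octan-2-one | [N-]=[N+]=CC(=O)[C@](C)(Oc1ccc(O[Si](C(C)C)(C(C)C)C(C)C)c(Br)c1)CCCC(C)(C)O[Si](CC)(CC)CC | intermediate
18 | (R)-3-[3-bromo-4-(triisopropylsilyloxy)phenoxy]-3,7-dimethyl-7-(triethylsilyloxy)oct-1-en-1-one, the ketene (not isolated) | O=C=C[C@](C)(Oc1ccc(O[Si](C(C)C)(C(C)C)C(C)C)c(Br)c1)CCCC(C)(C)O[Si](CC)(CC)CC | intermediate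
19 | (R)-7-bromo-2-methyl-2-[4-methyl-4-(triethylsilyloxy)pentyl]-6-(triisopropylsilyloxy)chroman-4-one | CC(C)(O[Si](CC)(CC)CC)CCC[C@]1(C)CC(=O)c2cc(O[Si](C(C)C)(C(C)C)C(C)C)c(Br)cc2O1 | intermediate
20 | (R)-7-bromo-6-hydroxy-2-(4-hydroxy-4-methylpentyl)-2-methylchroman-4-one | CC(C)(O)CCC[C@]1(C)CC(=O)c2cc(O)c(Br)cc2O1 | target

Total step count: 12 (two for phenol 4, ten in the main line).
Longest linear sequence: 10 steps (steps 3 to 12, from 5 to 20).

Steps most likely to fail

Step 11 (Proposed new method). The ketene may be lost to dimerisation or to traces of water before it is acylated onto the ring. The acid may also ionise the tertiary C2–O1 ether at the ketene stage, so that C2 loses its configuration. The fallback sets out from 17 and comes back at 19, and makes the two bonds in two separate known operations. Silver-catalysed Wolff rearrangement in wet solvent (PhCO2Ag (cat.), Et3N, THF/H2O, rt; Arndt–Eistert homologation) should give (R)-3-[3-bromo-4-(triisopropylsilyloxy)phenoxy]-3,7-dimethyl-7-(triethylsilyloxy)octanoic acid F1. Treatment with 1-chloro-N,N,2-trimethylprop-1-en-1-amine (CH2Cl2, 0 °C) should give (R)-3-[3-bromo-4-(triisopropylsilyloxy)phenoxy]-3,7-dimethyl-7-(triethylsilyloxy)octanoyl chloride F2. Intramolecular Friedel–Crafts acylation with SnCl4 (CH2Cl2, −78 °C) should then close the ring to 19.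

Step 8. The hindered tertiary alcohol may fail to form the alkoxyphosphonium ion, or that ion may eliminate to the alkene faster than the phenoxide displaces it. The fallback sets out from 13 and comes back at 14, and replaces the azodicarboxylate activation by a preformed phosphinite and a quinone oxidant. Treatment of 13 with Ph2PCl, Et3N and DMAP (THF, 0 °C) should give allyl (S)-2-(diphenylphosphanyloxy)-2,6-dimethyl-6-(triethylsilyloxy)heptanoate F3. Condensation of this with phenol 4 and 2,6-dimethyl-1,4-benzoquinone (CH2Cl2, rt; Mukaiyama oxidation–reduction condensation, a method that gives tert-alkyl aryl ethers with inversion) should lead to 14.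

Step 4. The SN2 reaction of the unactivated homoallylic bromide may be so slow that enolate 9 decomposes or condenses with itself, or the enolate may act as a base and eliminate HBr from 8. The fallback sets out from 7 and comes back at 11, so it also bypasses step 5. Enolate 9 is alkylated with the far more reactive allyl bromide (LiN(iPr)2, THF, −78 °C) to give (2R,5S)-2-tert-butyl-5-methyl-5-(prop-2-en-1-yl)-1,3-dioxolan-4-one F4. Cross-metathesis with 2-methylbut-3-en-2-ol (second-generation Grubbs catalyst RuCl2(=CHPh)(H2IMes)(PCy3), CH2Cl2, 40 °C) should give (2R,5S)-2-tert-butyl-5-[(2E)-4-hydroxy-4-methylpent-2-en-1-yl]-5-methyl-1,3-dioxolan-4-one F5. Hydrogenation (H2, Pd/C, EtOAc, rt) should then give 11.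

Further compounds
F1 | step 11 | (R)-3-[3-bromo-4-(triisopropylsilyloxy)phenoxy]-3,7-dimethyl-7-(triethylsilyloxy)octanoic acid | OC(=O)C[C@](C)(Oc1ccc(O[Si](C(C)C)(C(C)C)C(C)C)c(Br)c1)CCCC(C)(C)O[Si](CC)(CC)CC
F2 | step 11 | (R)-3-[3-bromo-4-(triisopropylsilyloxy)phenoxy]-3,7-dimethyl-7-(triethylsilyloxy)octanoyl chloride | ClC(=O)C[C@](C)(Oc1ccc(O[Si](C(C)C)(C(C)C)C(C)C)c(Br)c1)CCCC(C)(C)O[Si](CC)(CC)CC
F3 | step 8 | allyl (S)-2-(diphenylphosphanyloxy)-2,6-dimethyl-6-(triethylsilyloxy)heptanoate | C=CCOC(=O)[C@@](C)(OP(c1ccccc1)c1ccccc1)CCCC(C)(C)O[Si](CC)(CC)CC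
F4 | step 4 | (2R,5S)-2-tert-butyl-5-methyl-5-(prop-2-en-1-yl)-1,3-dioxolan-4-one | C[C@@]1(CC=C)O[C@@H](C(C)(C)C)OC1=O
F5 | step 4 | (2R,5S)-2-tert-butyl-5-[(2E)-4-hydroxy-4-methylpent-2-en-1-yl]-5-methyl-1,3-dioxolan-4-one | C[C@@]1(C/C=C/C(C)(C)O)O[C@@H](C(C)(C)C)OC1=O
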